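## Plan

- **Cuts:** the C-2 methylene of the oxolane is first taken back to a lactol (C-2–OH). The lactol is then cut at O-1–C-2 and at C-3–C-4, giving 3-(3,4-dimethoxyphenyl)propanal and (E)-3,4-dimethoxycinnamyl alcohol, two phenylpropane units joined as in the 8–8' coupling of lignan biosynthesis.
- **Enabling feature:** with C-2 as a formyl carbon, C-3 is an enamine α-carbon. C-4 is the β-carbon of an electron-rich styrene (its benzylic carbon sits on a 3,4-dimethoxyphenyl ring), and its CH2–OH arm (C-5, O-1) ends up 1,4 to the formyl carbon. Radical C-3–C-4 coupling is therefore followed in the same flask by O-1–C-2 hemiacetal closure of the only ring.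
- **Forward order:** alcohol oxidation; one enamine/photoredox/thiol step that joins the chain and closes the oxolane as its lactol; ionic hydrogenation that removes the lactol OH (the oxidation-level helper).
- **Stereochemistry:** C-3 (R) comes from the imidazolidinone catalyst, C-4 (R) from the relative topicity of the radical addition. The minor cis adduct becomes the achiral meso ether and is removed, so enantiopurity rests on the catalyst-set centre alone.

Key step: step 2

Assumption: 1 and 3 are taken as catalogue compounds, and the facial sense of the (2S,5S)-catalyst is taken from its usual shielding model; the (2R,5R)-antipode would be used if the opposite sense were found.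

## Route

Step 1
Reactants: 1 3-(3,4-dimethoxyphenyl)propan-1-ol
Product: 2 3-(3,4-dimethoxyphenyl)propanal
Conditions: TEMPO (10 mol %), PhI(OAc)2 (1.1 equiv), CH2Cl2, rt; used freshly
Reagents that add atoms: none
Why: Oxoammonium-mediated oxidation of a primary alcohol (TEMPO/PhI(OAc)2) should stop cleanly at the aldehyde under anhydrous conditions and leave the electron-rich ring untouched; no stereocentre is involved.

Step 2
Reactants: 2 3-(3,4-dimethoxyphenyl)propanal; 3 (E)-3-(3,4-dimethoxyphenyl)prop-2-en-1-ol
Product: 5 (3R,4R)-3,4-bis[(3,4-dimethoxyphenyl)methyl]oxolan-2-ol (lactol; both anomers), via γ-hydroxy aldehyde 4 (not isolated)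
Conditions: 3 (1.5 equiv), (2S,5S)-5-benzyl-2-tert-butyl-3-methylimidazolidin-4-one·CF3CO2H (20 mol %, second-generation imidazolidinone), [Ir(Fmppy)2(dtbbpy)]PF6 (1 mol %; Fmppy = cyclometalated 2-(4-fluorophenyl)-4-methylpyridine, dtbbpy = 4,4'-di-tert-butyl-2,2'-bipyridine), 2,4,6-triisopropylbenzenethiol (10 mol %), DME, H2O (3 equiv), blue LEDs, 0 °C; crude lactol taken on at once
Reagents that add atoms: none
Why: Proposed new method: 2 condenses with the amine to the (E)-enamine, the excited trivalent iridium photocatalyst oxidises it to the 3π-electron radical cation, this electrophilic carbon radical adds to the alkene carbon of 3 remote from the aryl group (giving the benzylic radical stabilised by the dimethoxyphenyl ring), the thiol delivers H to that radical, and hydrolysis of the iminium releases γ-hydroxy aldehyde 4, whose hydroxyl adds to the formyl carbon. The closest known reaction type is the enantioselective α-alkylation of aldehydes with terminal styrenes under combined enamine, photoredox and thiol hydrogen-atom-transfer catalysis (SOMO-type carbo-functionalisation of styrenes); new here are the 1,2-disubstituted styrenyl allylic alcohol as acceptor and the capture of the aldehyde by its hydroxyl, a sequence that parallels the 8–8' radical coupling and lactol formation of lignan biosynthesis. The oxolane closes by reversible 5-exo-trig hemiacetalisation, which a γ-hydroxy aldehyde strongly favours. C-3 of 5 (the aldehyde α-carbon) should be set R by the catalyst, whose tert-butyl group turns the enamine π-system away and whose benzyl group shields one face; C-4 is set by the relative topicity of the addition, where an open transition state in which the CH2OH arm of the alkene avoids the α-benzyl group is expected to favour the trans (3R,4R) adduct; the lactol carbon is uncontrolled and is removed in step 3. The step needs oxidation of the enamine in preference to the dimethoxyarenes and the styrene (secured by a photocatalyst of modest excited-state potential), addition at the correct alkene carbon (secured by benzylic radical stability) and retention of the α-centre (secured by its rapid masking as the lactol); the minor cis adduct leads after step 3 to the achiral meso ether, so it costs material but not enantiopurity.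

Step 3
Reactants: 5 (3R,4R)-3,4-bis[(3,4-dimethoxyphenyl)methyl]oxolan-2-ol
Product: 6 (3R,4R)-3,4-bis[(3,4-dimethoxyphenyl)methyl]oxolane (trans-3,4-bis(3,4-dimethoxybenzyl)tetrahydrofuran)
Conditions: Et3SiH (3 equiv), BF3·OEt2 (1.5 equiv), CH2Cl2, −78 °C; chromatography then crystallisation
Reagents that add atoms: none
Why: BF3 ionises the lactol to the cyclic oxocarbenium ion and Et3SiH delivers hydride to it at low temperature (ionic hydrogenation, the standard reductive deoxygenation of lactols to cyclic ethers), both anomers converging on one ion; no stereocentre is formed or touched, and the meso cis ether from the minor adduct of step 2 is separated here as a diastereomer.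

## Compound list

1 | 3-(3,4-dimethoxyphenyl)propan-1-ol | COc1ccc(CCCO)cc1OC | starting material
2 | 3-(3,4-dimethoxyphenyl)propanal | COc1ccc(CCC=O)cc1OC | intermediate
3 | (E)-3-(3,4-dimethoxyphenyl)prop-2-en-1-ol | COc1ccc(/C=C/CO)cc1OC | starting material
4 | (2R,3R)-2,3-bis[(3,4-dimethoxyphenyl)methyl]-4-hydroxybutanal | COc1ccc(C[C@@H](CO)[C@H](C=O)Cc2ccc(OC)c(OC)c2)cc1OC | intermediate (not isolated)
5 | (3R,4R)-3,4-bis[(3,4-dimethoxyphenyl)methyl]oxolan-2-ol, both anomers | COc1ccc(C[C@H]2COC(O)[C@@H]2Cc2ccc(OC)c(OC)c2)cc1OC | intermediate
6 | (3R,4R)-3,4-bis[(3,4-dimethoxyphenyl)methyl]oxolane | COc1ccc(C[C@H]2COC[C@@H]2Cc2ccc(OC)c(OC)c2)cc1OC | target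

## Step count and risks

Total steps: 3. Longest linear sequence: 3 steps (1 → 2 → 5 → 6).

Steps most likely to fail, riskiest first:

**Step 2.** What may go wrong:
- weak facial discrimination at the alkene carbon, so that much material goes to the cis adduct;
- slow radical addition to a 1,2-disubstituted alkene;
- loss of the thiol by thiol–ene addition;
- photosensitised E/Z isomerisation of 3;
- epimerisation of the α-centre before reduction, which would turn cis adduct into the wrong enantiomer of the trans series.

Fallback with known chemistry, fixing the ether tether first and setting out from 3: base-catalysed conjugate addition of 3 to acrylonitrile (benzyltrimethylammonium hydroxide cat.) gives 3-{[(E)-3-(3,4-dimethoxyphenyl)prop-2-en-1-yl]oxy}propanenitrile F1. DIBAL-H (toluene, −78 °C) followed by mild acid hydrolysis gives 3-{[(E)-3-(3,4-dimethoxyphenyl)prop-2-en-1-yl]oxy}propanal F2. Intramolecular enamine/photoredox/thiol α-alkylation of F2, a known reaction type for aldehydes tethered to styrenes, uses the same photocatalyst and thiol but the (2R,5R)-imidazolidinone, because the formyl carbon is now exocyclic. It closes the ring 5-exo-trig with trans selectivity from the cyclic transition state and should give (3R,4R)-4-[(3,4-dimethoxyphenyl)methyl]oxolane-3-carbaldehyde F3. Addition of 3,4-dimethoxyphenylmagnesium bromide (THF, −78 °C) gives (3,4-dimethoxyphenyl)[(3R,4R)-4-[(3,4-dimethoxyphenyl)methyl]oxolan-3-yl]methanol F4 as a carbinol epimer mixture. Hydrogenolysis of the benzylic hydroxyl (H2, Pd/C, AcOH, cat. HClO4) returns to the route at 6.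

**Step 3.** What may go wrong: capture of the oxocarbenium ion by the neighbouring electron-rich ring (Friedel–Crafts closure to a tetralin), or loss of the α-proton to an enol ether with epimerisation.

Fallback that avoids the cation, setting out from 5: NaBH4 (MeOH, 0 °C) reduces the open-chain aldehyde tautomer to (2R,3R)-2,3-bis[(3,4-dimethoxyphenyl)methyl]butane-1,4-diol F5. Acid-catalysed cyclodehydration of this 1,4-diol (cat. p-toluenesulfonic acid, toluene, reflux with water removal; displacement at a primary carbon, stereocentres untouched) returns to the route at 6.

**Step 1.** What may go wrong: over-oxidation to the acid, attack of the hypervalent iodine oxidant on the electron-rich ring, or aldol self-condensation of the aldehyde on isolation.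

Fallback by a redox-neutral route, setting out from 3: ruthenium-catalysed redox isomerisation of the allylic alcohol (RuCl(C5H5)(PPh3)2 cat., Et3NH·PF6, dioxane, 100 °C) converts 3 directly into the saturated aldehyde and returns to the route at 2. No new compound is made (F0), and both halves of the target then come from the single building block 3.

Further compounds
F1 | step 2 | 3-{[(E)-3-(3,4-dimethoxyphenyl)prop-2-en-1-yl]oxy}propanenitrile | COc1ccc(/C=C/COCCC#N)cc1OC
F2 | step 2 | 3-{[(E)-3-(3,4-dimethoxyphenyl)prop-2-en-1-yl]oxy}propanal | COc1ccc(/C=C/COCCC=O)cc1OC
F3 | step 2 | (3R,4R)-4-[(3,4-dimethoxyphenyl)methyl]oxolane-3-carbaldehyde | COc1ccc(C[C@H]2COC[C@@H]2C=O)cc1OC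
F4 | step 2 | (3,4-dimethoxyphenyl)[(3R,4R)-4-[(3,4-dimethoxyphenyl)methyl]oxolan-3-yl]methanol, carbinol epimers | COc1ccc(C[C@H]2COC[C@@H]2C(O)c2ccc(OC)c(OC)c2)cc1OC
F5 | step 3 | (2R,3R)-2,3-bis[(3,4-dimethoxyphenyl)methyl]butane-1,4-diol | COc1ccc(C[C@@H](CO)[C@H](CO)Cc2ccc(OC)c(OC)c2)cc1OC
F0 | step 1 | none | none
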